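The molar minute, the charge of L times the time, is our clock: θ = C·t. Steps with two partners (L + Z, L + Q, 2 Q) run on θ at a fixed loading of Z, but Z → X runs on t.

common to all: Z 5 mol%
- amber: L 0.075 M; run made earlier
- ochre: L 0.11 M; run made earlier
- flask: L 0.15 M; time 10 min

| run | time / min | E / % | L / % |
|---|---|---|---|
| amber | 0.667 | 0 | 98 |
| amber | 1.33 | 0 | 99 |
| amber | 3.00 | 2 | 98 |
| amber | 8.00 | 12 | 89 |
| ochre | 2.00 | 6 | 96 |
| ochre | 4.00 | 6 | 93 |
| ochre | 6.00 | 13 | 89 |
| ochre | 8.00 | 17 | 85 |

(standard deviation of a reading: 1.5 percentage points)

- average number of monomer units in a chain (chains begun, living or dead) at 10 min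
- part of the L that has reacted at 10 min

- the average divides the monomer in chains by the number of chains begun, living and dead together
- the numbers in the tables scatter with a standard deviation of 1.5 percentage points
- what may be going on: L + Z -> Q + E; L + Q -> E + Q; 2 Q -> J; Z -> X
- the earlier runs do not show the number of chains; that part of a forecast is a guess

We read κ, the logarithmic loss of L per molar minute, from the last readings.

| run, time | θ | L left | κ |
|---|---|---|---|
| amber, 8.00 min | 36.0 M·s | 89% | 0.194 M⁻¹ min⁻¹ |
| ochre, 8.00 min | 52.8 M·s | 85% | 0.185 M⁻¹ min⁻¹ |

Their mean is 0.189 M⁻¹ min⁻¹, and this is our reading of κ, taken as a pseudo-first-order constant of L per unit of charge.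

Now the ladder for the flask. Amber still read E at 0% at 1.33 min, and the flask reaches that θ at 0.665 min. Next comes the asked 10 min, later than that lag. Last comes the half-life of L, 24.4 min, longer than the asked time, so we expect L to remain the main species.

A first pass with L at its charge gives the reacted part of L, c = 28.4%. Going round once more with the mean L over the run gives 24.4%. If every Z began a chain, the average chain length dp would be 4.88, and fewer chains would raise it; that count is a guess.

The forecast, higher than our c, gives c = 36% (26% to 48%) and dp = 12 (7 to 24), holding that “fractional conversion curves upward with time”.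

The flask gives c = 28.9% and dp = 7.27.

    L + Z → Q + E (k = 1.88 M⁻¹ min⁻¹)
    L + Q → E + Q, rate k2*[Q]*[L] (k = 7.98 M⁻¹ min⁻¹)
    2 Q → J (k = 5.49 M⁻¹ min⁻¹)
    Z → X (k = 0.0491 min⁻¹)

The flask's κ, from 71% of L left, is 0.228 M⁻¹ min⁻¹, above our 0.189 M⁻¹ min⁻¹. In the flask at 5.48 min the step L + Q uses L 14 times as fast as the step L + Z. In the flask the half-life of L by L + Z alone, with the other concentrations held at their charge, is 49 min, long against 10 min. For the neighbour charged with 0.60 M of L, at the same loading and time, our κ gives 67.8%, and that flask reached 66.7%.

The readings stem from a simulated flask on assumed constants, and the scatter is random.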